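**Plan**

- Retrosynthesis: the acrylic acid is cut back to a malonate on C4 (C2=C1 by decarboxylative methylenation, C4–C2 by allylic alkylation). Ring C and the lactone are cut together at C7–C8 and C4–C9 (intramolecular Diels–Alder through the C12–O11–C10 acrylate). C13 is stripped of C7 and C12 (two enolate alkylations). Last, O17–C16 and C18–C19 are cut.
- Enabling feature: the O17–C18 ether bridge spans bridgeheads C16 and C19 of the 6-oxabicyclo[3.2.1]octan-3-one (carbocycle C13–C14–C15–C16–C20–C19). Without the bridge that ring is achiral 4,4-dimethylcyclohexa-2,5-dienone with homotopic β-carbons C19 and C16, so one methanol can deliver C18 to C19 and O17 to C16.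
- Forward order: the tetrahydrofuran bridge comes first (step 2). It is opened to an enone so that C13 can be made quaternary (C12, then C7). Lactone and cyclohexene ring C then close in one cycloaddition, the bridge is re-closed, and the side chain is finished.
- Stereochemistry: C19 from the chiral amine; C16 from the bridge geometry; C13 from allylation anti to C18; C7 and C8 from the endo cycloaddition on the diene face anti to C19; C4 from Mitsunobu inversion followed by palladium allylation with retention.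

Key step: step 2

Remark: atoms are numbered along the target SMILES (C1 = CH2 of the acrylic acid, C2, C3 = CO2H, C4–C9 = cyclohexane, C10 = lactone C=O, O11, C12, C13 = spiro carbon, C14 = ketone, C15, C16, O17, C18, C19, C20 = CMe2). Each chiral catalyst is taken in the antipode that gives the configuration drawn.

**Route**

Step 1
Reactants: 1 4,4-dimethylcyclohex-2-en-1-one
Product: 2 4,4-dimethylcyclohexa-2,5-dien-1-one
Conditions: IBX (2.5 equiv), DMSO/fluorobenzene 1:2, 80 °C
Reagents that add atoms: none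
Why: IBX dehydrogenation of a ketone to its α,β-unsaturated derivative introduces the second double bond at the only CH2–CH2 unit left, the quaternary C4 blocking aromatisation; no stereocentre is formed.

Step 2
Reactants: 2 4,4-dimethylcyclohexa-2,5-dien-1-one; 3 methanol
Product: 5 (1S,5R)-8,8-dimethyl-6-oxabicyclo[3.2.1]octan-3-one, via hydroxy enone 4 (not isolated)
Conditions: (n-Bu4N)4[W10O32] (2 mol %), trans-2-(9H-carbazol-9-yl)cyclohexan-1-amine (20 mol %), CF3CO2H (40 mol %), MeOH/MeCN 1:1, 365 nm LEDs, 25 °C; then Et3N, 25 °C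
Reagents that add atoms: none
Why: Proposed new method: photoexcited decatungstate abstracts a hydrogen atom from methanol and the nucleophilic hydroxymethyl radical adds to one of the two β-carbons (C19) of the chiral iminium ion formed from dienone 2 and the primary amine; reduction of the resulting α-iminyl radical cation (carbazole relay, then back electron transfer from the reduced polyoxotungstate) gives an enamine that hydrolyses to hydroxy enone 4. The closest known reaction type is the enantioselective photochemical radical conjugate addition to cyclic enones through chiral primary-amine iminium ions with decatungstate hydrogen-atom transfer, and decatungstate hydroxyalkylation of electron-poor alkenes with alcohols is also established, whereas desymmetrisation of an unsubstituted cross-conjugated dienone is the untested element. The tetrahydrofuran ring (C19–C18–O17–C16–C20) then closes by 5-exo-trig oxa-Michael addition of the C18 hydroxyl to the remaining enone, which completes the 6-oxabicyclo[3.2.1]octane. C19 is set by the catalyst, which must select one β-carbon and one face of the iminium ion, and C16 follows from the substrate because the one-carbon bridge C20 can only be spanned cis. The step needs mono-addition, secured because ring closure removes the second enone, and selective hydrogen abstraction from methanol, secured by using it as cosolvent with a dienone that carries only strong methyl C–H bonds.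

Step 3
Reactants: 5 (1S,5R)-8,8-dimethyl-6-oxabicyclo[3.2.1]octan-3-one
Product: 6 (5S)-5-{[(tert-butyldimethylsilyl)oxy]methyl}-4,4-dimethylcyclohex-2-en-1-one
Conditions: TBSCl, DBU, CH2Cl2, 0 to 25 °C
Reagents that add atoms: tert-butyldimethylsilyl chloride, CC(C)(C)[Si](C)(C)Cl
Why: Base-mediated retro-oxa-Michael (E1cB) opening of the β-alkoxy ketone is reversible and silylation of the released primary alcohol drains the equilibrium to an enone whose only enolisable position is C13; C19 is untouched and C16 becomes sp2.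

Step 4
Reactants: 6 (5S)-5-{[(tert-butyldimethylsilyl)oxy]methyl}-4,4-dimethylcyclohex-2-en-1-one
Product: 7 (5S,6R)-5-{[(tert-butyldimethylsilyl)oxy]methyl}-6-{[(4-methoxybenzyl)oxy]methyl}-4,4-dimethylcyclohex-2-en-1-one
Conditions: LiN(i-Pr)2, THF, −78 °C; then 4-MeOC6H4CH2OCH2Cl, −78 to −40 °C
Reagents that add atoms: 4-methoxybenzyl chloromethyl ether, COc1ccc(COCCl)cc1
Why: Kinetic α'-deprotonation of the cyclohexenone (no γ-hydrogen competes because C20 is quaternary) and enolate alkylation with an α-chloro ether install C12 on C13; the 5,6-trans isomer is expected, but this stereocentre is erased by enolisation in step 5.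

Step 5
Reactants: 7 (5S,6R)-5-{[(tert-butyldimethylsilyl)oxy]methyl}-6-{[(4-methoxybenzyl)oxy]methyl}-4,4-dimethylcyclohex-2-en-1-one
Product: 8 (5R,6S)-6-allyl-5-{[(tert-butyldimethylsilyl)oxy]methyl}-6-{[(4-methoxybenzyl)oxy]methyl}-4,4-dimethylcyclohex-2-en-1-one
Conditions: LiN(i-Pr)2, THF/DMPU, −78 °C; then allyl bromide, −78 to −30 °C
Reagents that add atoms: allyl bromide, C=CCBr
Why: Enolate C-allylation creates the quaternary centre, the allyl group entering the cross-conjugated enolate anti to the pseudoaxial CH2OTBS group on the neighbouring C19 (trans-2,3 rule), so that C7 ends trans and C12 cis to C18 and C13 is set.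

Step 6
Reactants: 8 (5R,6S)-6-allyl-5-{[(tert-butyldimethylsilyl)oxy]methyl}-6-{[(4-methoxybenzyl)oxy]methyl}-4,4-dimethylcyclohex-2-en-1-one
Product: 9 (2E)-4-[(1S,6R)-6-{[(tert-butyldimethylsilyl)oxy]methyl}-1-{[(4-methoxybenzyl)oxy]methyl}-5,5-dimethyl-2-oxocyclohex-3-en-1-yl]but-2-enal
Conditions: crotonaldehyde (5 equiv), second-generation Grubbs catalyst RuCl2(=CHPh)(PCy3)(H2IMes) (5 mol %), CH2Cl2, 40 °C
Reagents that add atoms: (E)-but-2-enal, C/C=C/C=O
Why: Olefin cross-metathesis of the terminal alkene with an excess of enal gives the (E)-enal, while the cis-disubstituted, neopentylic double bond of the ring enone is inert to the catalyst.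

Step 7
Reactants: 9 (2E)-4-[(1S,6R)-6-{[(tert-butyldimethylsilyl)oxy]methyl}-1-{[(4-methoxybenzyl)oxy]methyl}-5,5-dimethyl-2-oxocyclohex-3-en-1-yl]but-2-enal
Product: 10 (2E)-4-[(1S,6R)-6-{[(tert-butyldimethylsilyl)oxy]methyl}-1-(hydroxymethyl)-5,5-dimethyl-2-oxocyclohex-3-en-1-yl]but-2-enal
Conditions: DDQ, CH2Cl2/pH 7 buffer, 0 °C
Reagents that add atoms: none
Why: Oxidative cleavage of the p-methoxybenzyl ether with DDQ leaves silyl ether, enone and enal untouched; the alcohol is acylated at once to forestall oxa-Michael addition to the enal.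

Step 8
Reactants: 10 (2E)-4-[(1S,6R)-6-{[(tert-butyldimethylsilyl)oxy]methyl}-1-(hydroxymethyl)-5,5-dimethyl-2-oxocyclohex-3-en-1-yl]but-2-enal
Product: 11 [(1S,6R)-6-{[(tert-butyldimethylsilyl)oxy]methyl}-5,5-dimethyl-2-oxo-1-[(2E)-4-oxobut-2-en-1-yl]cyclohex-3-en-1-yl]methyl prop-2-enoate
Conditions: acryloyl chloride, i-Pr2NEt, CH2Cl2, −40 °C
Reagents that add atoms: acryloyl chloride, C=CC(=O)Cl
Why: O-acylation of the primary alcohol with an acid chloride installs C10, C8 and C9; because C13 is now quaternary the β-acyloxy ketone cannot eliminate.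

Step 9
Reactants: 11 [(1S,6R)-6-{[(tert-butyldimethylsilyl)oxy]methyl}-5,5-dimethyl-2-oxo-1-[(2E)-4-oxobut-2-en-1-yl]cyclohex-3-en-1-yl]methyl prop-2-enoate
Product: 13 (1S,4a'R,6R,7'R,8a'S)-7'-[(tert-butyldimethylsilyl)oxy]-6-{[(tert-butyldimethylsilyl)oxy]methyl}-5,5-dimethyl-4a',7',8',8a'-tetrahydrospiro[cyclohex-3-ene-1,4'-isochromene]-1',2(3'H)-dione, via silyloxydiene 12 (not isolated)
Conditions: TBSOTf, Et3N, CH2Cl2, −78 to 0 °C; then toluene, BHT, 120 °C (sealed tube)
Reagents that add atoms: tert-butyldimethylsilyl triflate, CC(C)(C)[Si](C)(C)OS(=O)(=O)C(F)(F)F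
Why: Soft γ-enolisation of the enal gives the (1E,3E)-silyloxydiene, which undergoes an ester-tethered intramolecular Diels–Alder reaction; the tether fixes the regiochemistry (C7–C8 and C4–C9), the endo position of the tether carbonyl gives the cis ring fusion with C13, C10 and the C4 oxygen all cis, and the diene face is chosen with the bulky C19 anti to the forming C7–C8 bond and the carbonyl C14 in the inside position.

Step 10
Reactants: 13 (1S,4a'R,6R,7'R,8a'S)-7'-[(tert-butyldimethylsilyl)oxy]-6-{[(tert-butyldimethylsilyl)oxy]methyl}-5,5-dimethyl-4a',7',8',8a'-tetrahydrospiro[cyclohex-3-ene-1,4'-isochromene]-1',2(3'H)-dione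
Product: 15 (1R,2S,4a'R,5R,7'R,8a'S)-7'-hydroxy-8,8-dimethyl-4a',7',8',8a'-tetrahydrospiro[6-oxabicyclo[3.2.1]octane-2,4'-isochromene]-1',3(3'H)-dione, via diol enone 14 (not isolated)
Conditions: HF·pyridine, THF, 0 to 25 °C; then DBU (0.1 equiv), CH2Cl2, 0 °C
Reagents that add atoms: none
Why: Desilylation frees both hydroxyls and the C18 alcohol re-adds to the enone by the same 5-exo-trig oxa-Michael addition as in step 2, C16 being set cis to C18 by the bridge geometry.

Step 11
Reactants: 15 (1R,2S,4a'R,5R,7'R,8a'S)-7'-hydroxy-8,8-dimethyl-4a',7',8',8a'-tetrahydrospiro[6-oxabicyclo[3.2.1]octane-2,4'-isochromene]-1',3(3'H)-dione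
Product: 16 (1R,2S,4a'R,5R,7'S,8a'S)-8,8-dimethyl-1',3-dioxo-4a',7',8',8a'-tetrahydrospiro[6-oxabicyclo[3.2.1]octane-2,4'-isochromen]-7'(3'H)-yl 4-nitrobenzoate
Conditions: 4-O2NC6H4CO2H, PPh3, DIAD, THF, 0 to 25 °C
Reagents that add atoms: 4-nitrobenzoic acid, O=C(O)c1ccc(cc1)[N+](=O)[O-]
Why: Mitsunobu esterification inverts the allylic C4 carbinol by SN2 displacement, which puts the leaving group on the convex face, trans to C13.

Step 12
Reactants: 16 (1R,2S,4a'R,5R,7'S,8a'S)-8,8-dimethyl-1',3-dioxo-4a',7',8',8a'-tetrahydrospiro[6-oxabicyclo[3.2.1]octane-2,4'-isochromen]-7'(3'H)-yl 4-nitrobenzoate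
Product: 17 dibenzyl 2-[(1R,2S,4a'R,5R,7'S,8a'S)-8,8-dimethyl-1',3-dioxo-4a',7',8',8a'-tetrahydrospiro[6-oxabicyclo[3.2.1]octane-2,4'-isochromen]-7'(3'H)-yl]propanedioate
Conditions: CH2(CO2Bn)2, NaH, Pd(PPh3)4 (5 mol %), THF, 0 to 50 °C
Reagents that add atoms: dibenzyl malonate, O=C(CC(=O)OCc1ccccc1)OCc1ccccc1
Why: Tsuji–Trost allylic alkylation, in which zerovalent palladium ionises the ester with inversion and the malonate attacks the less hindered allyl terminus C4 anti to the metal, gives overall retention, so C2 ends trans to C13 as in the target.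

Step 13
Reactants: 17 dibenzyl 2-[(1R,2S,4a'R,5R,7'S,8a'S)-8,8-dimethyl-1',3-dioxo-4a',7',8',8a'-tetrahydrospiro[6-oxabicyclo[3.2.1]octane-2,4'-isochromen]-7'(3'H)-yl]propanedioate
Product: 18 2-[(1R,2S,4a'R,5R,7'R,8a'S)-8,8-dimethyl-1',3-dioxo-4a',5',6',7',8',8a'-hexahydrospiro[6-oxabicyclo[3.2.1]octane-2,4'-isochromen]-7'(3'H)-yl]propanedioic acid
Conditions: H2 (1 atm), 10% Pd/C, EtOAc, 25 °C
Reagents that add atoms: none
Why: Heterogeneous hydrogenation saturates the C5=C6 double bond and hydrogenolyses both benzyl esters in one operation; no stereocentre is formed or touched.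

Step 14
Reactants: 18 2-[(1R,2S,4a'R,5R,7'R,8a'S)-8,8-dimethyl-1',3-dioxo-4a',5',6',7',8',8a'-hexahydrospiro[6-oxabicyclo[3.2.1]octane-2,4'-isochromen]-7'(3'H)-yl]propanedioic acid
Product: 20 2-[(1R,2S,4a'R,5R,7'R,8a'S)-8,8-dimethyl-1',3-dioxo-4a',5',6',7',8',8a'-hexahydrospiro[6-oxabicyclo[3.2.1]octane-2,4'-isochromen]-7'(3'H)-yl]prop-2-enoic acid (CNP0268721.2), via Mannich base 19 (not isolated)
Conditions: (CH2O)n, Et2NH, EtOAc, 0 to 70 °C
Reagents that add atoms: formaldehyde, C=O
Why: Mannich reaction of the malonic acid with formaldehyde and diethylamine followed by decarboxylative loss of the amine (decarboxylative methylenation) gives the 2-substituted acrylic acid, and C4 is not epimerisable under these conditions.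

**Compound list**

1 | 4,4-dimethylcyclohex-2-en-1-one | CC1(C)CCC(=O)C=C1 | starting material
2 | 4,4-dimethylcyclohexa-2,5-dien-1-one | CC1(C)C=CC(=O)C=C1 | intermediate
3 | methanol | CO | starting material
4 | (5S)-5-(hydroxymethyl)-4,4-dimethylcyclohex-2-en-1-one | O=C1C=CC(C)(C)[C@@H](CO)C1 | intermediate
5 | (1S,5R)-8,8-dimethyl-6-oxabicyclo[3.2.1]octan-3-one | O=C1C[C@H]2OC[C@@H](C1)C2(C)C | intermediate
6 | (5S)-5-{[(tert-butyldimethylsilyl)oxy]methyl}-4,4-dimethylcyclohex-2-en-1-one | O=C1C=CC(C)(C)[C@@H](CO[Si](C)(C)C(C)(C)C)C1 | intermediate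
7 | (5S,6R)-5-{[(tert-butyldimethylsilyl)oxy]methyl}-6-{[(4-methoxybenzyl)oxy]methyl}-4,4-dimethylcyclohex-2-en-1-one (5,6-trans) | COc1ccc(cc1)COC[C@@H]2C(=O)C=CC(C)(C)[C@H]2CO[Si](C)(C)C(C)(C)C | intermediate
8 | (5R,6S)-6-allyl-5-{[(tert-butyldimethylsilyl)oxy]methyl}-6-{[(4-methoxybenzyl)oxy]methyl}-4,4-dimethylcyclohex-2-en-1-one (allyl trans, CH2OPMB cis to CH2OTBS) | COc1ccc(cc1)COC[C@@]2(CC=C)C(=O)C=CC(C)(C)[C@H]2CO[Si](C)(C)C(C)(C)C | intermediate
9 | (2E)-4-[(1S,6R)-6-{[(tert-butyldimethylsilyl)oxy]methyl}-1-{[(4-methoxybenzyl)oxy]methyl}-5,5-dimethyl-2-oxocyclohex-3-en-1-yl]but-2-enal | COc1ccc(cc1)COC[C@@]2(C/C=C/C=O)C(=O)C=CC(C)(C)[C@H]2CO[Si](C)(C)C(C)(C)C | intermediate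
10 | (2E)-4-[(1S,6R)-6-{[(tert-butyldimethylsilyl)oxy]methyl}-1-(hydroxymethyl)-5,5-dimethyl-2-oxocyclohex-3-en-1-yl]but-2-enal | OC[C@@]1(C/C=C/C=O)C(=O)C=CC(C)(C)[C@H]1CO[Si](C)(C)C(C)(C)C | intermediate
11 | [(1S,6R)-6-{[(tert-butyldimethylsilyl)oxy]methyl}-5,5-dimethyl-2-oxo-1-[(2E)-4-oxobut-2-en-1-yl]cyclohex-3-en-1-yl]methyl prop-2-enoate | C=CC(=O)OC[C@@]1(C/C=C/C=O)C(=O)C=CC(C)(C)[C@H]1CO[Si](C)(C)C(C)(C)C | intermediate
12 | [(1S,6R)-1-[(1E,3E)-4-{[tert-butyl(dimethyl)silyl]oxy}buta-1,3-dien-1-yl]-6-{[(tert-butyldimethylsilyl)oxy]methyl}-5,5-dimethyl-2-oxocyclohex-3-en-1-yl]methyl prop-2-enoate | C=CC(=O)OC[C@@]1(/C=C/C=C/O[Si](C)(C)C(C)(C)C)C(=O)C=CC(C)(C)[C@H]1CO[Si](C)(C)C(C)(C)C | intermediate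
13 | (1S,4a'R,6R,7'R,8a'S)-7'-[(tert-butyldimethylsilyl)oxy]-6-{[(tert-butyldimethylsilyl)oxy]methyl}-5,5-dimethyl-4a',7',8',8a'-tetrahydrospiro[cyclohex-3-ene-1,4'-isochromene]-1',2(3'H)-dione (cis-fused lactone; H4, H7 and H8 all on the face opposite to C13) | CC(C)(C)[Si](C)(C)O[C@H]1C=C[C@@H]2[C@H](C1)C(=O)OC[C@]21C(=O)C=CC(C)(C)[C@H]1CO[Si](C)(C)C(C)(C)C | intermediate
14 | (1S,4a'R,6R,7'R,8a'S)-7'-hydroxy-6-(hydroxymethyl)-5,5-dimethyl-4a',7',8',8a'-tetrahydrospiro[cyclohex-3-ene-1,4'-isochromene]-1',2(3'H)-dione | O[C@H]1C=C[C@@H]2[C@H](C1)C(=O)OC[C@]21C(=O)C=CC(C)(C)[C@H]1CO | intermediate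
15 | (1R,2S,4a'R,5R,7'R,8a'S)-7'-hydroxy-8,8-dimethyl-4a',7',8',8a'-tetrahydrospiro[6-oxabicyclo[3.2.1]octane-2,4'-isochromene]-1',3(3'H)-dione (C4–OH cis to C13) | O[C@H]1C=C[C@@H]2[C@H](C1)C(=O)OC[C@]21C(=O)C[C@H]2OC[C@@H]1C2(C)C | intermediate
16 | (1R,2S,4a'R,5R,7'S,8a'S)-8,8-dimethyl-1',3-dioxo-4a',7',8',8a'-tetrahydrospiro[6-oxabicyclo[3.2.1]octane-2,4'-isochromen]-7'(3'H)-yl 4-nitrobenzoate (C4–O trans to C13) | O=C(O[C@@H]1C=C[C@@H]2[C@H](C1)C(=O)OC[C@]21C(=O)C[C@H]2OC[C@@H]1C2(C)C)c1ccc(cc1)[N+](=O)[O-] | intermediate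
17 | dibenzyl 2-[(1R,2S,4a'R,5R,7'S,8a'S)-8,8-dimethyl-1',3-dioxo-4a',7',8',8a'-tetrahydrospiro[6-oxabicyclo[3.2.1]octane-2,4'-isochromen]-7'(3'H)-yl]propanedioate | O=C(OCc1ccccc1)C(C(=O)OCc1ccccc1)[C@@H]1C=C[C@@H]2[C@H](C1)C(=O)OC[C@]21C(=O)C[C@H]2OC[C@@H]1C2(C)C | intermediate
18 | 2-[(1R,2S,4a'R,5R,7'R,8a'S)-8,8-dimethyl-1',3-dioxo-4a',5',6',7',8',8a'-hexahydrospiro[6-oxabicyclo[3.2.1]octane-2,4'-isochromen]-7'(3'H)-yl]propanedioic acid | OC(=O)C(C(=O)O)[C@@H]1CC[C@@H]2[C@H](C1)C(=O)OC[C@]21C(=O)C[C@H]2OC[C@@H]1C2(C)C | intermediate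
19 | 2-[(diethylamino)methyl]-2-[(1R,2S,4a'R,5R,7'R,8a'S)-8,8-dimethyl-1',3-dioxo-4a',5',6',7',8',8a'-hexahydrospiro[6-oxabicyclo[3.2.1]octane-2,4'-isochromen]-7'(3'H)-yl]propanedioic acid | CCN(CC)CC(C(=O)O)(C(=O)O)[C@@H]1CC[C@@H]2[C@H](C1)C(=O)OC[C@]21C(=O)C[C@H]2OC[C@@H]1C2(C)C | intermediate
20 | 2-[(1R,2S,4a'R,5R,7'R,8a'S)-8,8-dimethyl-1',3-dioxo-4a',5',6',7',8',8a'-hexahydrospiro[6-oxabicyclo[3.2.1]octane-2,4'-isochromen]-7'(3'H)-yl]prop-2-enoic acid, CNP0268721.2 (4R,7R,8S,13S,16R,19R in the numbering used here) | C=C(C(=O)O)[C@@H]1CC[C@@H]2[C@H](C1)C(=O)OC[C@]21C(=O)C[C@H]2OC[C@@H]1C2(C)C | target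

**Step count and risks**

Total step count: 14. Longest linear sequence: 14 steps (fully linear from 1).

Steps most likely to fail:

1. Step 2 (proposed new method).
   - What may go wrong: the iminium ion of an unsubstituted, symmetric dienone may not hold the radical to one β-carbon and one face. A racemic addition to the free dienone may compete. Hydrogen abstraction from the ether C–H bonds of the product may lead to further alkylation.
   - Fallback with known chemistry, from 2 back to 5: copper-catalysed enantioselective conjugate addition of the hydroxymethyl anion equivalent (isopropoxydimethylsilyl)methylmagnesium chloride (CuBr·SMe2, chiral ferrocenyl diphosphine of the Josiphos type, t-BuOMe, −78 °C) desymmetrises the dienone to silylmethyl enone F1. This reaction type is established for cyclic enones and for desymmetrising 4,4-disubstituted cyclohexadienones with organometallic reagents. Tamao–Fleming oxidation (H2O2, KF, KHCO3, THF/MeOH) then unveils hydroxy enone 4, which closes under the basic conditions to 5.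

2. Step 9.
   - What may go wrong: the cycloaddition may be slow, because the tether forces the C7–C8/C4–C9 pairing against the polarisation of the silyloxydiene and the ester must reach its s-cis rotamer. The silyl dienol ether may then be lost, the acrylate may polymerise, or endo and facial selectivity may erode at the temperature needed.
   - Fallback, from 9 back to 13: TBSOTf/Et3N converts 9 into PMB-protected dienol silyl ether F2. Maleic anhydride (toluene, 25 °C), a symmetric and far more reactive dienophile, gives endo anhydride adduct F3 without a tether or a regiochemical question. DDQ removes the PMB group and the freed C12 alcohol opens the anhydride at the proximal carbonyl C10 to give lactone acid F4. Esterification with 2-mercaptopyridine N-oxide (DCC) gives thiohydroxamate ester F5, and photolysis with t-BuSH (Barton reductive decarboxylation) removes the surplus carboxyl at C9 and delivers 13. This answers the rate problem; the diene face still depends on C19 shielding.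

3. Step 5.
   - What may go wrong: facial discrimination at the tetrasubstituted enolate may be insufficient, since the pseudoaxial methyl on C20 shields the face anti to C18. β-Elimination of the p-methoxybenzyl oxide or O-allylation may also compete.
   - Fallback, from 7 back to 8: the potassium enolate (KN(SiMe3)2, THF, −78 °C) is O-acylated with allyl chloroformate to allyl enol carbonate F6. Decarboxylative allylic alkylation with Pd2(dba)3 and a chiral phosphinooxazoline ligand (t-Bu-PHOX, THF, 25 °C) then forms the quaternary centre under catalyst control, the ligand antipode being chosen to place the allyl group trans to C18, and gives 8.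

Further compounds
F1 | step 2 | (5S)-5-{[dimethyl(propan-2-yloxy)silyl]methyl}-4,4-dimethylcyclohex-2-en-1-one | O=C1C=CC(C)(C)[C@@H](C[Si](C)(C)OC(C)C)C1
F2 | step 9 | (5R,6S)-6-[(1E,3E)-4-{[tert-butyl(dimethyl)silyl]oxy}buta-1,3-dien-1-yl]-5-{[(tert-butyldimethylsilyl)oxy]methyl}-6-{[(4-methoxybenzyl)oxy]methyl}-4,4-dimethylcyclohex-2-en-1-one | COc1ccc(cc1)COC[C@@]2(/C=C/C=C/O[Si](C)(C)C(C)(C)C)C(=O)C=CC(C)(C)[C@H]2CO[Si](C)(C)C(C)(C)C
F3 | step 9 | endo maleic anhydride adduct of F2: cis-cyclohex-4-ene-1,2-dicarboxylic anhydride carrying the C4 silyloxy group and the C13 ring at C7, all ring substituents cis | CC(C)(C)[Si](C)(C)O[C@H]1C=C[C@@H]([C@]2(COCc3ccc(OC)cc3)C(=O)C=CC(C)(C)[C@H]2CO[Si](C)(C)C(C)(C)C)[C@H]4C(=O)OC(=O)[C@H]41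
F4 | step 9 | lactone acid: compound 13 carrying a carboxyl group on C9, cis to the lactone carbonyl | CC(C)(C)[Si](C)(C)O[C@H]1C=C[C@@H]2[C@H]([C@H]1C(=O)O)C(=O)OC[C@]21C(=O)C=CC(C)(C)[C@H]1CO[Si](C)(C)C(C)(C)C
F5 | step 9 | 2-thioxopyridin-1(2H)-yl ester of F4 | CC(C)(C)[Si](C)(C)O[C@H]1C=C[C@@H]2[C@H]([C@H]1C(=O)ON3C=CC=CC3=S)C(=O)OC[C@]21C(=O)C=CC(C)(C)[C@H]1CO[Si](C)(C)C(C)(C)C
F6 | step 5 | prop-2-en-1-yl (3R)-3-{[(tert-butyldimethylsilyl)oxy]methyl}-2-{[(4-methoxybenzyl)oxy]methyl}-4,4-dimethylcyclohexa-1,5-dien-1-yl carbonate | C=CCOC(=O)OC1=C(COCc2ccc(OC)cc2)[C@H](CO[Si](C)(C)C(C)(C)C)C(C)(C)C=C1
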